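**Retrosynthetic overview**
1. Target 26 ⇒ diol 25 ⇒ macrocyclic alcohol 23: the two acetates and the methacrylate are put on last.
2. 23 ⇒ open diene 22 by ring-closing metathesis at C4=C5 (vinyl + isopropenyl); this closes the ten-membered carbocycle onto the finished butenolide.
3. 22 ⇒ C7–C8 bond by Ni/Cr (Nozaki–Hiyama–Kishi) coupling of west β-iodobutenolide 20 with east aldehyde 12.
4. 20 ⇒ carbonylative lactonisation of an E-diiodide from a resolved vinyl propargylic alcohol (C6); 12 ⇒ Cu–box Mukaiyama aldol of a 1,2-diketone (C10).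
5. Ring order: butenolide (step 11), then ten-membered ring (step 13).

Numbering used: germacrane numbering, C1 ketone, C4=C5, C6 lactone carbinol, C7=C11, C8 ester carbinol, C10 tertiary carbinol, C12 lactone carbonyl, C13 CH2O. The target is 4Z,6R,8S,10R.

Assumption: the facial sense of the Cu–box aldol on the 1,2-diketone is taken to be the one known for pyruvate esters, so the (R,R)-ligand gives the R carbinol (otherwise the (S,S)-ligand is used).

**East fragment**

Step 1
Reactants: 1 3,3-dimethoxybutan-2-one; 2 3-bromo-2-methylprop-1-ene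
Product: 4 2,2-dimethoxy-6-methylhept-6-en-3-one, via lithium enolate 3 (not isolated)
Conditions: LDA, THF, −78 °C; then 2, DMPU, −78 to 0 °C
Reagents that add atoms: none
Why: Enolate alkylation (SN2 on an allylic bromide); ketone 1 has a single enolisable position, so only one regioisomer can form and no stereocentre is made.

Step 2
Reactants: 4 2,2-dimethoxy-6-methylhept-6-en-3-one
Product: 5 6-methylhept-6-ene-2,3-dione
Conditions: 1 M aq. HCl, THF, rt
Reagents that add atoms: water, O
Why: Acid-catalysed ketal hydrolysis frees the 1,2-diketone; the isolated 1,1-disubstituted alkene is inert to dilute acid at room temperature.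

Step 3
Reactants: 6 S-ethyl ethanethioate
Product: 8 1-(ethylsulfanyl)-1-[(trimethylsilyl)oxy]ethene, via lithium thioenolate 7 (not isolated)
Conditions: LDA, THF, −78 °C; Me3SiCl
Reagents that add atoms: chlorotrimethylsilane, C[Si](C)(C)Cl
Why: O-silylation of the thioester enolate gives the ketene S,O-acetal that serves as the Mukaiyama nucleophile.

Step 4
Reactants: 5 6-methylhept-6-ene-2,3-dione; 8 1-(ethylsulfanyl)-1-[(trimethylsilyl)oxy]ethene
Product: 10 S-ethyl (3R)-3-hydroxy-3,7-dimethyl-4-oxooct-7-enethioate, via trimethylsilyl ether 9 (not isolated)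
Conditions: Cu(OTf)2 (10 mol%), (R,R)-tBu-box (11 mol%), THF, −78 °C; then 1 M HCl, THF
Reagents that add atoms: none
Why: Evans catalytic enantioselective Mukaiyama aldol: the diketone chelates divalent copper, the enolsilane attacks the less hindered methyl ketone carbonyl from the face left open by the tert-butyl groups, which sets C10 as R, and acid work-up cleaves the silyl ether.

Step 5
Reactants: 10 S-ethyl (3R)-3-hydroxy-3,7-dimethyl-4-oxooct-7-enethioate
Product: 11 S-ethyl (3R)-3,7-dimethyl-4-oxo-3-[(triethylsilyl)oxy]oct-7-enethioate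
Conditions: Et3SiOTf, 2,6-lutidine, CH2Cl2, −78 to 0 °C
Reagents that add atoms: triethylsilyl trifluoromethanesulfonate, CC[Si](CC)(CC)OS(=O)(=O)C(F)(F)F
Why: Silyl triflate silylation of the hindered tertiary aldol hydroxyl blocks retro-aldol cleavage and β-elimination in the next steps.

Step 6
Reactants: 11 S-ethyl (3R)-3,7-dimethyl-4-oxo-3-[(triethylsilyl)oxy]oct-7-enethioate
Product: 12 (3R)-3,7-dimethyl-4-oxo-3-[(triethylsilyl)oxy]oct-7-enal
Conditions: Et3SiH, Pd/CaCO3 poisoned with Pb(OAc)2 (5 mol% Pd), acetone, rt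
Reagents that add atoms: none
Why: Fukuyama reduction (Pd insertion into the C–S bond, hydride transfer from the silane) stops at the aldehyde and leaves ketone, silyl ether and, on the poisoned catalyst, the alkene untouched.

**West fragment**

Step 7
Reactants: 13 prop-2-yn-1-ol
Product: 14 tert-butyldimethyl(prop-2-yn-1-yloxy)silane
Conditions: TBSCl, imidazole, CH2Cl2, 0 °C to rt
Reagents that add atoms: tert-butylchlorodimethylsilane, CC(C)(C)[Si](C)(C)Cl
Why: Standard silyl ether formation protects the future C13 hydroxyl.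

Step 8
Reactants: 14 tert-butyldimethyl(prop-2-yn-1-yloxy)silane; 15 acrolein
Product: 17 rac-6-[(tert-butyldimethylsilyl)oxy]hex-1-en-4-yn-3-ol, via lithium acetylide 16 (not isolated)
Conditions: n-BuLi, THF, −78 °C; then 15, −78 °C; aq. NH4Cl
Reagents that add atoms: none
Why: 1,2-Addition of a lithium acetylide to the enal at low temperature gives the racemic vinyl propargylic alcohol.

Step 9
Reactants: 17 rac-6-[(tert-butyldimethylsilyl)oxy]hex-1-en-4-yn-3-ol
Product: 18 (3R)-6-[(tert-butyldimethylsilyl)oxy]hex-1-en-4-yn-3-ol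
Conditions: Ti(OiPr)4, D-(−)-diisopropyl tartrate, tBuOOH (0.6 equiv), 4 Å sieves, CH2Cl2, −20 °C, stopped at about 55% conversion
Reagents that add atoms: none
Why: Sharpless kinetic resolution: with D-(−)-tartrate the S alcohol is epoxidised at its vinyl group much faster, so the R alcohol (C6 of the target) is recovered in high ee.

Step 10
Reactants: 18 (3R)-6-[(tert-butyldimethylsilyl)oxy]hex-1-en-4-yn-3-ol
Product: 19 (3R,4E)-6-[(tert-butyldimethylsilyl)oxy]-4,5-diiodohexa-1,4-dien-3-ol
Conditions: I2 (1.2 equiv), CH2Cl2, 0 °C to rt, dark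
Reagents that add atoms: iodine, II
Why: Electrophilic anti addition of iodine to the alkyne gives the E-diiodoalkene, which places the C5 iodine cis to the carbinol carbon; the vinyl group does not add iodine irreversibly.

Step 11
Reactants: 19 (3R,4E)-6-[(tert-butyldimethylsilyl)oxy]-4,5-diiodohexa-1,4-dien-3-ol
Product: 20 (5R)-3-{[(tert-butyldimethylsilyl)oxy]methyl}-4-iodo-5-vinylfuran-2(5H)-one
Conditions: CO (1 atm), PdCl2(PPh3)2 (5 mol%), K2CO3, THF, 40 °C
Reagents that add atoms: carbon monoxide, [C-]#[O+]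
Why: Palladium-catalysed carbonylative lactonisation: only the acylpalladium formed at the C–I bond cis to the carbinol can be trapped by the hydroxyl, which closes the butenolide, keeps the other iodine on the β-carbon and does not touch the stereocentre.

**Coupling and endgame**

Step 12
Reactants: 12 (3R)-3,7-dimethyl-4-oxo-3-[(triethylsilyl)oxy]oct-7-enal; 20 (5R)-3-{[(tert-butyldimethylsilyl)oxy]methyl}-4-iodo-5-vinylfuran-2(5H)-one
Product: 22 (5R)-3-{[(tert-butyldimethylsilyl)oxy]methyl}-4-{(1S,3R)-1-hydroxy-3,7-dimethyl-4-oxo-3-[(triethylsilyl)oxy]oct-7-en-1-yl}-5-vinylfuran-2(5H)-one, via alkenylchromium dichloride 21 (not isolated)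
Conditions: CrCl2 (4 equiv), NiCl2 (5 mol%), Kishi oxazoline–sulfonamide ligand (antipode for Re-face addition), Et3N, THF/MeCN, rt
Reagents that add atoms: none
Why: Nozaki–Hiyama–Kishi coupling: the alkenylchromium species made from the β-iodobutenolide adds to the aldehyde only (the ketone is inert), and the chiral chromium sulfonamide complex directs attack to the Re face, which sets C8 as S.

Step 13
Reactants: 22 (the diene from step 12)
Product: 23 (4Z,6R,8S,10R)-13-[(tert-butyldimethylsilyl)oxy]-8-hydroxy-1-oxo-10-[(triethylsilyl)oxy]germacra-4,7(11)-dien-12,6-olide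
Conditions: second-generation Grubbs catalyst (2 × 10 mol%), 1,4-benzoquinone (20 mol%), toluene (1 mM), 90 °C
Reagents that add atoms: none
Why: Ring-closing metathesis of the vinyl and isopropenyl groups closes the ten-membered ring with loss of ethylene; the ring size and the fused butenolide enforce the cis (Z) trisubstituted C4=C5 bond.

Step 14
Reactants: 23 (macrocyclic alcohol)
Product: 24 (4Z,6R,8S,10R)-13-[(tert-butyldimethylsilyl)oxy]-8-(methacryloyloxy)-1-oxo-10-[(triethylsilyl)oxy]germacra-4,7(11)-dien-12,6-olide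
Conditions: methacrylic anhydride, Et3N, DMAP (cat.), CH2Cl2, 0 °C to rt
Reagents that add atoms: methacrylic anhydride, C=C(C)C(=O)OC(=O)C(C)=C
Why: DMAP-catalysed acylation of the only free hydroxyl (C8); it follows the metathesis so that the methacrylate cannot take part in ring closure.

Step 15
Reactants: 24 (bis-silyl ether)
Product: 25 (4Z,6R,8S,10R)-10,13-dihydroxy-8-(methacryloyloxy)-1-oxogermacra-4,7(11)-dien-12,6-olide
Conditions: HF·pyridine, pyridine, THF, 0 °C to rt
Reagents that add atoms: none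
Why: Fluoride-mediated desilylation removes the primary TBS and tertiary TES ethers under buffered conditions that leave lactone and methacrylate intact.

Step 16
Reactants: 25 (diol)
Product: 26 (4Z,6R,8S,10R)-10,13-diacetoxy-8-(methacryloyloxy)-1-oxogermacra-4,7(11)-dien-12,6-olide (CNP0115165.2)
Conditions: Ac2O, DMAP, Et3N, CH2Cl2, rt to 35 °C
Reagents that add atoms: acetic anhydride, CC(=O)OC(C)=O
Why: DMAP-catalysed (Steglich-type) acetylation esterifies the primary C13 hydroxyl and, more slowly, the tertiary C10 hydroxyl in one operation without touching a stereocentre.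

**Compound list**
1 | 3,3-dimethoxybutan-2-one | CC(=O)C(C)(OC)OC | starting material
2 | 3-bromo-2-methylprop-1-ene | C=C(C)CBr | starting material
3 | lithium 3,3-dimethoxybut-1-en-2-olate | [Li]OC(=C)C(C)(OC)OC | intermediate (not isolated)
4 | 2,2-dimethoxy-6-methylhept-6-en-3-one | CC(OC)(OC)C(=O)CCC(C)=C | intermediate
5 | 6-methylhept-6-ene-2,3-dione | CC(=O)C(=O)CCC(C)=C | intermediate
6 | S-ethyl ethanethioate | CCSC(C)=O | starting material
7 | lithium 1-(ethylsulfanyl)ethen-1-olate | [Li]OC(=C)SCC | intermediate (not isolated)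
8 | 1-(ethylsulfanyl)-1-[(trimethylsilyl)oxy]ethene | C=C(SCC)O[Si](C)(C)C | intermediate
9 | S-ethyl (3R)-3,7-dimethyl-4-oxo-3-[(trimethylsilyl)oxy]oct-7-enethioate | CCSC(=O)C[C@@](C)(O[Si](C)(C)C)C(=O)CCC(C)=C | intermediate (not isolated)
10 | S-ethyl (3R)-3-hydroxy-3,7-dimethyl-4-oxooct-7-enethioate | CCSC(=O)C[C@@](C)(O)C(=O)CCC(C)=C | intermediate
11 | S-ethyl (3R)-3,7-dimethyl-4-oxo-3-[(triethylsilyl)oxy]oct-7-enethioate | CCSC(=O)C[C@@](C)(O[Si](CC)(CC)CC)C(=O)CCC(C)=C | intermediate
12 | (3R)-3,7-dimethyl-4-oxo-3-[(triethylsilyl)oxy]oct-7-enal | O=CC[C@@](C)(O[Si](CC)(CC)CC)C(=O)CCC(C)=C | intermediate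
13 | prop-2-yn-1-ol | C#CCO | starting material
14 | tert-butyldimethyl(prop-2-yn-1-yloxy)silane | C#CCO[Si](C)(C)C(C)(C)C | intermediate
15 | acrolein (prop-2-enal) | C=CC=O | starting material
16 | lithium acetylide of 14 | [Li]C#CCO[Si](C)(C)C(C)(C)C | intermediate (not isolated)
17 | rac-6-[(tert-butyldimethylsilyl)oxy]hex-1-en-4-yn-3-ol | C=CC(O)C#CCO[Si](C)(C)C(C)(C)C | intermediate
18 | (3R)-6-[(tert-butyldimethylsilyl)oxy]hex-1-en-4-yn-3-ol | C=C[C@@H](O)C#CCO[Si](C)(C)C(C)(C)C | intermediate
19 | (3R,4E)-6-[(tert-butyldimethylsilyl)oxy]-4,5-diiodohexa-1,4-dien-3-ol | C=C[C@@H](O)/C(I)=C(\I)CO[Si](C)(C)C(C)(C)C | intermediate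
20 | (5R)-3-{[(tert-butyldimethylsilyl)oxy]methyl}-4-iodo-5-vinylfuran-2(5H)-one | C=C[C@H]1OC(=O)C(CO[Si](C)(C)C(C)(C)C)=C1I | intermediate
21 | alkenylchromium dichloride from 20 | C=C[C@H]1OC(=O)C(CO[Si](C)(C)C(C)(C)C)=C1[Cr](Cl)Cl | intermediate (not isolated)
22 | (5R)-3-{[(tert-butyldimethylsilyl)oxy]methyl}-4-{(1S,3R)-1-hydroxy-3,7-dimethyl-4-oxo-3-[(triethylsilyl)oxy]oct-7-en-1-yl}-5-vinylfuran-2(5H)-one | C=C[C@H]1OC(=O)C(CO[Si](C)(C)C(C)(C)C)=C1[C@@H](O)C[C@@](C)(O[Si](CC)(CC)CC)C(=O)CCC(C)=C | intermediate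
23 | (4Z,6R,8S,10R)-13-[(tert-butyldimethylsilyl)oxy]-8-hydroxy-1-oxo-10-[(triethylsilyl)oxy]germacra-4,7(11)-dien-12,6-olide | O[C@H]1C[C@@](C)(O[Si](CC)(CC)CC)C(=O)CC/C(C)=C\[C@H]2OC(=O)C(CO[Si](C)(C)C(C)(C)C)=C12 | intermediate
24 | 8-O-methacrylate of 23 | C=C(C)C(=O)O[C@H]1C[C@@](C)(O[Si](CC)(CC)CC)C(=O)CC/C(C)=C\[C@H]2OC(=O)C(CO[Si](C)(C)C(C)(C)C)=C12 | intermediate
25 | (4Z,6R,8S,10R)-10,13-dihydroxy-8-(methacryloyloxy)-1-oxogermacra-4,7(11)-dien-12,6-olide | C=C(C)C(=O)O[C@H]1C[C@@](C)(O)C(=O)CC/C(C)=C\[C@H]2OC(=O)C(CO)=C12 | intermediate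
26 | (4Z,6R,8S,10R)-10,13-diacetoxy-8-(methacryloyloxy)-1-oxogermacra-4,7(11)-dien-12,6-olide (CNP0115165.2) | C=C(C)C(=O)O[C@H]1C[C@@](C)(OC(C)=O)C(=O)CC/C(C)=C\[C@H]2OC(=O)C(COC(C)=O)=C12 | target

**Step count**
Total steps: 16. Longest linear sequence: 10 (steps 1, 2, 4, 5, 6, 12–16; the west branch 7–11 followed by 12–16 is equally long; step 3 is a one-step side branch).

**Three steps most likely to fail**

Step 13 (ring-closing metathesis). A strained ten-membered ring with a trisubstituted olefin may close slowly and lose out to oligomerisation. The fallback sets out from 22 and comes back at 23. The C8 carbinol of 22 is oxidised with Dess–Martin periodinane to the open-chain dienone F1, which removes the free hydroxyl next to the reacting olefin and flattens the C7–C8–C9 segment. Metathesis of F1 under the same dilution gives the macrocyclic enone F2. CBS reduction of F2 at low temperature, with the oxazaborolidine antipode that delivers hydride to the Re face of the C8 carbonyl, then gives 23; the C1 ketone, shielded by the quaternary C10, should react far more slowly. In this variant C8 is set after the ring is closed.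

Step 12 (Nozaki–Hiyama–Kishi coupling). The coupling itself should proceed, but the β-silyloxy aldehyde has an inherent 1,3-anti preference that opposes the required 8S configuration, so ligand control may be poor. The fallback sets out from 12 and 20 and comes back at 24. The coupling is run without chiral ligand and the major 8R product, the 8-epi alcohol F3, is isolated. Metathesis of F3 gives the 8-epi macrocyclic alcohol F4. F4 is then esterified with methacrylic acid under Mitsunobu conditions (PPh3, DIAD), which inverts C8 and gives 24 directly.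

Step 11 (carbonylative lactonisation of the diiodide). This has no close precedent; palladium may strip iodine to return the alkyne, or the product iodide may react further. The fallback sets out from acrolein 15 and comes back at 20. Lithium ethyl propiolate is added to 15 to give racemic ethyl 4-hydroxyhex-5-en-2-ynoate F5. Sharpless kinetic resolution with D-(−)-diisopropyl tartrate, as in step 9, leaves ethyl (4R)-4-hydroxyhex-5-en-2-ynoate F6. F6 is treated with MgI2 and paraformaldehyde: iodide adds to the ynoate, the allenoate is hydroxymethylated, and reversible iodide addition funnels the geometry to the isomer that lactonises. This gives (5R)-3-(hydroxymethyl)-4-iodo-5-vinylfuran-2(5H)-one F7, which is silylated (TBSCl, imidazole) to 20. Here the lactone carbonyl is present before the iodine is introduced.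

**Further compounds**
F1 | step 13 | (5R)-3-{[(tert-butyldimethylsilyl)oxy]methyl}-4-{(3R)-3,7-dimethyl-1,4-dioxo-3-[(triethylsilyl)oxy]oct-7-en-1-yl}-5-vinylfuran-2(5H)-one | C=C[C@H]1OC(=O)C(CO[Si](C)(C)C(C)(C)C)=C1C(=O)C[C@@](C)(O[Si](CC)(CC)CC)C(=O)CCC(C)=C
F2 | step 13 | (4Z,6R,10R)-13-[(tert-butyldimethylsilyl)oxy]-1,8-dioxo-10-[(triethylsilyl)oxy]germacra-4,7(11)-dien-12,6-olide | O=C1C[C@@](C)(O[Si](CC)(CC)CC)C(=O)CC/C(C)=C\[C@H]2OC(=O)C(CO[Si](C)(C)C(C)(C)C)=C12
F3 | step 12 | 8-epi-22, (5R)-3-{[(tert-butyldimethylsilyl)oxy]methyl}-4-{(1R,3R)-1-hydroxy-3,7-dimethyl-4-oxo-3-[(triethylsilyl)oxy]oct-7-en-1-yl}-5-vinylfuran-2(5H)-one | C=C[C@H]1OC(=O)C(CO[Si](C)(C)C(C)(C)C)=C1[C@H](O)C[C@@](C)(O[Si](CC)(CC)CC)C(=O)CCC(C)=C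
F4 | step 12 | 8-epi-23, (4Z,6R,8R,10R)-13-[(tert-butyldimethylsilyl)oxy]-8-hydroxy-1-oxo-10-[(triethylsilyl)oxy]germacra-4,7(11)-dien-12,6-olide | O[C@@H]1C[C@@](C)(O[Si](CC)(CC)CC)C(=O)CC/C(C)=C\[C@H]2OC(=O)C(CO[Si](C)(C)C(C)(C)C)=C12
F5 | step 11 | rac-ethyl 4-hydroxyhex-5-en-2-ynoate | C=CC(O)C#CC(=O)OCC
F6 | step 11 | ethyl (4R)-4-hydroxyhex-5-en-2-ynoate | C=C[C@@H](O)C#CC(=O)OCC
F7 | step 11 | (5R)-3-(hydroxymethyl)-4-iodo-5-vinylfuran-2(5H)-one | C=C[C@H]1OC(=O)C(CO)=C1I
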